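The earlier runs and the new flask stem from a simulated flask for an exercise; noise was put on by code.

Start with what Tuesday's flask leaves unaccounted for. After 3.00 min the readings show 10.9% of the charge as L and 61.0% as J, so 28.1% has gone elsewhere. In Sunday's flask, at 3.00 min, that leftover is 23.6%.

| flask | L | D | Q | remark | time |
|---|---|---|---|---|---|
| Tuesday's | 2 mM | 25 mM | 3 mM | run made earlier |  |
| Sunday's | 2 mM | 50 mM | 4.5 mM | run made earlier |  |
| dusk | 2.0 mM | 25.0 mM | 4.50 mM |  | 5.0 min |
| autumn | 3.0 mM | 25.0 mM | 4.50 mM |  | 5.0 min |
| noon | 5.0 mM | 25.0 mM | 4.50 mM |  | 5.0 min |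

| run | time / min | J / % | L / % |
|---|---|---|---|
| Tuesday's | 0.250 | 11.9 | 84.1 |
| Tuesday's | 0.417 | 17.9 | 72.3 |
| Tuesday's | 0.833 | 32.3 | 54.5 |
| Tuesday's | 1.50 | 47.5 | 34.0 |
| Tuesday's | 3.00 | 61.0 | 10.9 |
| Sunday's | 0.667 | 31.2 | 57.7 |
| Sunday's | 1.33 | 50.1 | 35.1 |
| Sunday's | 2.00 | 58.4 | 20.6 |
| Sunday's | 2.50 | 64.5 | 12.8 |
| Sunday's | 3.00 | 67.1 | 9.3 |

(standard deviation of a reading: 1 percentage point)

- the numbers in the tables scatter by 1 percentage point (one standard deviation)
- a reading or a percentage of J counts all its forms, free or not
- the concentration of J that is asked is that of its free form alone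
- "hardly changes" means that all values lie within two and a half points (for a concentration: within two and a half percent of the largest)

* [J] (only what is free in solution) at the end for dusk, autumn, noon, in this order
* the shape of the row from first to last (falls, then rises / rises all the way / falls all the way / rises, then falls / hardly changes)

Compare two rates at one moment: L going to J, and L going elsewhere. Divide that ratio by [D]/[Q]. Tuesday's readings give 0.260 and Sunday's give 0.256. Their mean is 0.258. This is the split S, J formed per L lost elsewhere, divided by [D]/[Q]. You would call it a selectivity factor. Two runs cannot separate the two orders, so I take first order in each. The decay of L moves little between the runs, with a rate constant read as 0.739 /min on Tuesday and 0.792 /min on Sunday.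

Now run dusk slowly, by my own reckoning. In the first instants, J forms 1.43 times as fast as the other loss, so J takes a share of 58.9% of the L consumed. Through the middle, I assume each L lost elsewhere takes one Q and each J takes one D. Q then falls faster than D as a fraction of its charge, so the ratio drifts upward. By the end, at Tuesday's rate constant, 2.49% of L remains. The drift is stronger at noon, where my reckoning with the starting share puts the final [D]/[Q] near 9.02. I therefore expect J in all its forms near 1.18 mM at dusk and a little above 2.95 mM at noon. The readings count every form of J, so they do not show the free part.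

The forecast gives 1.41 mM, 2.11 mM and 3.52 mM, shape rises all the way. It takes a selectivity of 0.72 against my 0.588, and says “I assume free ≈ total”.

The flask gives 0.110 mM, 0.111 mM and 0.111 mM, shape hardly changes.

    L ⇌ X (K = 0.0142, k = 0.0155 /s)
    D + X → J (k = 110 /M/s)
    Q + X → E (k = 408 /M/s)
    J ⇌ Z (K = 0.470, k = 0.00256 /s)
    G ⇌ J, rate k5*(cs5 - [J]) while solid is left; crystals form when [J] > cs5 (solubility = 0.110 mM, k = 0.950 /s)

Put the split to use. At noon it reckons 2.95 mM of J in all its forms. Of that, 0.111 mM is free, which leaves 2.84 mM for crystals G, and the noon flask holds 2.96 mM of G. At dusk the same subtraction leaves 1.07 mM, and G stands at 1.05 mM. Free J ends near its saturation value, 0.11 mM, and that saturation turns the shape of the row. With it taken away, the noon flask ends at 2.31 mM rather than 0.111 mM.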